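**Plan**

- The retrosynthesis first cuts the Ar–CH2–Ar bridge between the two 2,6-dihydroxy-4-methoxyphenyl rings (ring A left, ring C right), which leads back to a Mannich base of the left benzophenone and the free right benzophenone.
- The left benzophenone is cut at two bonds of ring A, the aryl–carbonyl bond and the neighbouring aryl–O bond, giving an ortho-silylaryl triflate and benzyl-protected orsellinic acid. The enabling feature is that in ring A the ketone carbon sits on C1 and a hydroxyl oxygen on the adjacent C2, with a second oxygen on C6; this 1,2-pairing of C-acyl and O is what an aryne gives when it takes up a carboxylic acid across its C–O bond.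
- The right benzophenone is cut at the aryl–carbonyl bond of ring C only, back to an aryl ester of the bromophenol that also serves the aryne precursor. The methoxy-bearing acid is paired with a cold anionic acyl shift so that a hot cesium phenoxide never sits beside its small ortho-methoxy group, and the aryne precursor is consumed only once.
- Forward: no ring is formed at any stage. 5-Methoxyresorcinol gives the bromophenol and the aryne precursor, methyl orsellinate gives both acids, the aryne insertion makes the left ketone, an anionic Fries shift makes the right ketone, and the halves are joined through an ortho-quinone methide before global debenzylation.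
- The target has no stereocentre, so no stereochemical control is needed.

Key step: step 8

Remark: lithiation of bis-acetal 2 is assumed to occur at the carbon between the two methoxymethoxy groups (the stronger pair of directing groups), and methyl orsellinate is used in place of the free, decarboxylation-prone orsellinic acid.

**Route**

Step 1
Reactants: 1 5-methoxyresorcinol
Product: 2 1-methoxy-3,5-bis(methoxymethoxy)benzene
Conditions: NaH (2.4 equiv), MOMCl (2.4 equiv), DMF, 0 °C → rt
Reagents that add atoms: chloromethyl methyl ether, COCCl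
Why: Williamson-type O-alkylation of both sodium phenoxides gives the bis(acetal) ether, whose two acetal oxygens later direct the metalation.

Step 2
Reactants: 2 1-methoxy-3,5-bis(methoxymethoxy)benzene
Product: 4 2-bromo-5-methoxy-1,3-bis(methoxymethoxy)benzene, via aryllithium 3 (not isolated)
Conditions: n-BuLi (1.1 equiv), THF, 0 °C; then BrCH2CH2Br, −78 °C → rt
Reagents that add atoms: 1,2-dibromoethane, BrCCBr
Why: Directed ortho-metalation should take place at the carbon flanked by the two chelating methoxymethoxy groups, and the aryllithium is brominated by halogen transfer from 1,2-dibromoethane.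

Step 3
Reactants: 4 2-bromo-5-methoxy-1,3-bis(methoxymethoxy)benzene
Product: 5 2-bromo-5-methoxy-3-(methoxymethoxy)phenol
Conditions: HCl (cat.), MeOH, 0 °C → rt, stopped at partial conversion; recovered 4 resubjected
Reagents that add atoms: none
Why: Acid-catalysed acetal methanolysis of one of the two equivalent methoxymethyl ethers, where only mono- versus double cleavage has to be managed, by limiting conversion and recycling recovered 4.

Step 4
Reactants: 5 2-bromo-5-methoxy-3-(methoxymethoxy)phenol
Product: 6 [2-bromo-5-methoxy-3-(methoxymethoxy)phenoxy]trimethylsilane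
Conditions: (Me3Si)2NH, THF, reflux; then concentration
Reagents that add atoms: hexamethyldisilazane, C[Si](C)(C)N[Si](C)(C)C
Why: O-silylation of the phenol with hexamethyldisilazane gives the aryl silyl ether needed for oxygen-to-carbon silyl transfer, with ammonia as the only by-product.

Step 5
Reactants: 6 [2-bromo-5-methoxy-3-(methoxymethoxy)phenoxy]trimethylsilane
Product: 9 5-methoxy-3-(methoxymethoxy)-2-(trimethylsilyl)phenyl trifluoromethanesulfonate, via aryllithium 7 (not isolated), via lithium 2-silylphenolate 8 (not isolated)
Conditions: n-BuLi, THF, −100 °C → −80 °C; then Tf2O, −100 °C → rt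
Reagents that add atoms: trifluoromethanesulfonic anhydride, O=S(=O)(OS(=O)(=O)C(F)(F)F)C(F)(F)F
Why: Bromine–lithium exchange is followed by a 1,3 retro-Brook shift of silicon from oxygen to the lithiated carbon, and the lithium phenoxide is trapped by triflic anhydride, the standard entry to ortho-silylaryl triflates.

Step 6
Reactants: 10 methyl orsellinate (methyl 2,4-dihydroxy-6-methylbenzoate)
Product: 11 methyl 2,4-bis(benzyloxy)-6-methylbenzoate
Conditions: BnBr (2.5 equiv), K2CO3, DMF, 60 °C
Reagents that add atoms: benzyl bromide, BrCc1ccccc1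
Why: Double Williamson benzylation, in which the hydrogen-bonded 2-hydroxyl also reacts in warm DMF with excess bromide.

Step 7
Reactants: 11 methyl 2,4-bis(benzyloxy)-6-methylbenzoate
Product: 12 2,4-bis(benzyloxy)-6-methylbenzoic acid
Conditions: KOH, DMSO/H2O, 100 °C; then cold 1 M HCl
Reagents that add atoms: potassium hydroxide, [K+].[OH-]
Why: Saponification of the di-ortho-substituted methyl ester needs hot hydroxide in aqueous DMSO, and cold acidification avoids protodecarboxylation of the electron-rich acid.

Step 8
Reactants: 9 5-methoxy-3-(methoxymethoxy)-2-(trimethylsilyl)phenyl trifluoromethanesulfonate; 12 2,4-bis(benzyloxy)-6-methylbenzoic acid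
Product: 15 [2,4-bis(benzyloxy)-6-methylphenyl][2-hydroxy-4-methoxy-6-(methoxymethoxy)phenyl]methanone, via aryne 13 (not isolated), via cesium aryl anion 14 (not isolated)
Conditions: 12 (1.3 equiv), CsF (4 equiv), THF, 125 °C, sealed tube
Reagents that add atoms: none
Why: Fluoride attacks silicon of 9 and triflate leaves to give aryne 13; the cesium carboxylate of 12 adds through oxygen to the aryne carbon remote from the methoxymethoxy group, which places the aryl anion 14 on the carbon next to that inductively stabilising oxygen. The anion attacks the neighbouring ester carbonyl through a four-membered transition state and the adduct collapses with cleavage of the acyl C–O bond, so the acyl group moves from oxygen to carbon and a phenoxide remains; this is the known fluoride-induced insertion of arynes into the C–O bond of carboxylic acids to give ortho-hydroxyaryl ketones. No ring is closed and no stereocentre is created. The selectivity required is regiochemical and is secured by the 3-alkoxy substituent of the aryne (distortion of the aryne and inductive stabilisation of the ortho anion), so the ketone should land between the two oxygens and exactly one hydroxyl is set free. The competing path is protonation of 14 before the acyl shift, made more likely by the two ortho substituents on the acyl group; high temperature in THF and a slight excess of the acid over the aryne precursor are chosen to favour the shift and to limit arylation of the product phenoxide.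

Step 9
Reactants: 15 [2,4-bis(benzyloxy)-6-methylphenyl][2-hydroxy-4-methoxy-6-(methoxymethoxy)phenyl]methanone
Product: 16 [2,4-bis(benzyloxy)-6-methylphenyl](2,6-dihydroxy-4-methoxyphenyl)methanone
Conditions: HCl (3 M in MeOH), THF, 45 °C
Reagents that add atoms: none
Why: Acid-catalysed acetal methanolysis removes the methoxymethyl group while benzyl ethers and the ketone are untouched, leaving ring A with two equivalent free positions.

Step 10
Reactants: 16 [2,4-bis(benzyloxy)-6-methylphenyl](2,6-dihydroxy-4-methoxyphenyl)methanone
Product: 17 [2,4-bis(benzyloxy)-6-methylphenyl]{3-[(dimethylamino)methyl]-2,6-dihydroxy-4-methoxyphenyl}methanone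
Conditions: 37% aq. CH2O (1.0 equiv), 40% aq. Me2NH (1.1 equiv), premixed, EtOH, 0 °C → rt
Reagents that add atoms: formaldehyde, C=O; dimethylamine, CNC
Why: Phenolic Mannich reaction of the iminium ion at a position of ring A ortho to hydroxyl; both open positions are equivalent, so only over-aminomethylation has to be held back, by one equivalent of reagent at low temperature.

Step 11
Reactants: 10 methyl orsellinate
Product: 18 methyl 4-(benzyloxy)-2-hydroxy-6-methylbenzoate
Conditions: BnBr (1.05 equiv), K2CO3 (1.1 equiv), acetone, reflux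
Reagents that add atoms: benzyl bromide, BrCc1ccccc1
Why: Williamson benzylation is selective for the 4-hydroxyl because the 2-hydroxyl is hydrogen-bonded to the ester carbonyl and much less reactive under mild carbonate conditions.

Step 12
Reactants: 18 methyl 4-(benzyloxy)-2-hydroxy-6-methylbenzoate
Product: 19 methyl 4-(benzyloxy)-2-methoxy-6-methylbenzoate
Conditions: MeI (3 equiv), K2CO3, DMF, 50 °C
Reagents that add atoms: iodomethane, CI
Why: Williamson methylation of the remaining hydrogen-bonded phenol under more forcing conditions.

Step 13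
Reactants: 19 methyl 4-(benzyloxy)-2-methoxy-6-methylbenzoate
Product: 20 4-(benzyloxy)-2-methoxy-6-methylbenzoic acid
Conditions: KOH, DMSO/H2O, 100 °C; then cold 1 M HCl
Reagents that add atoms: potassium hydroxide, [K+].[OH-]
Why: Saponification of the hindered methyl ester as in step 7, with cold acidification to avoid decarboxylation.

Step 14
Reactants: 5 2-bromo-5-methoxy-3-(methoxymethoxy)phenol; 20 4-(benzyloxy)-2-methoxy-6-methylbenzoic acid
Product: 21 2-bromo-5-methoxy-3-(methoxymethoxy)phenyl 4-(benzyloxy)-2-methoxy-6-methylbenzoate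
Conditions: DCC (1.2 equiv), DMAP (0.2 equiv), CH2Cl2, 0 °C → rt
Reagents that add atoms: none
Why: Steglich esterification, in which the O-acylisourea formed from the acid and the carbodiimide passes the hindered aroyl group through the acylpyridinium ion to the phenol, the usual way aryl esters of orsellinic acids are made; the acetal, the benzyl ether and the aryl bromide are inert.

Step 15
Reactants: 21 2-bromo-5-methoxy-3-(methoxymethoxy)phenyl 4-(benzyloxy)-2-methoxy-6-methylbenzoate
Product: 23 [4-(benzyloxy)-2-methoxy-6-methylphenyl][2-hydroxy-4-methoxy-6-(methoxymethoxy)phenyl]methanone, via aryllithium 22 (not isolated)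
Conditions: n-BuLi (1.05 equiv), THF, −100 °C → −78 °C; then AcOH, −78 °C → rt
Reagents that add atoms: none
Why: Bromine–lithium exchange at the carbon flanked by two oxygens should outrun addition of n-BuLi to the di-ortho-substituted benzoate, and the aryllithium then attacks the adjacent ester carbonyl so that the aroyl group moves from oxygen to carbon (anionic Fries rearrangement, a 1,3 oxygen-to-carbon acyl shift) in a cold, proton-free medium before acetic acid frees the phenol.

Step 16
Reactants: 23 [4-(benzyloxy)-2-methoxy-6-methylphenyl][2-hydroxy-4-methoxy-6-(methoxymethoxy)phenyl]methanone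
Product: 24 [4-(benzyloxy)-2-methoxy-6-methylphenyl](2,6-dihydroxy-4-methoxyphenyl)methanone
Conditions: HCl (3 M in MeOH), THF, 45 °C
Reagents that add atoms: none
Why: Acid-catalysed acetal methanolysis as in step 9, giving ring C with two equivalent nucleophilic positions.

Step 17
Reactants: 17 [2,4-bis(benzyloxy)-6-methylphenyl]{3-[(dimethylamino)methyl]-2,6-dihydroxy-4-methoxyphenyl}methanone; 24 [4-(benzyloxy)-2-methoxy-6-methylphenyl](2,6-dihydroxy-4-methoxyphenyl)methanone
Product: 26 tri-O-benzyl ether of the target, {3-[(3-{[4-(benzyloxy)-2-methoxy-6-methylphenyl]carbonyl}-2,4-dihydroxy-6-methoxyphenyl)methyl]-2,6-dihydroxy-4-methoxyphenyl}[2,4-bis(benzyloxy)-6-methylphenyl]methanone, via ortho-quinone methide 25 (not isolated)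
Conditions: 24 (2 equiv), 1,4-dioxane, 100 °C, slow addition of 17, N2 sweep
Reagents that add atoms: none
Why: Thermal loss of dimethylamine from the ortho-hydroxybenzylamine gives ortho-quinone methide 25, which is C-alkylated in a Michael-type addition by ring C of 24 at one of its two equivalent positions ortho to hydroxyl (the known use of phenolic Mannich bases as benzylating agents), with excess 24 and slow addition holding back self-condensation.

Step 18
Reactants: 26 tri-O-benzyl ether of the target
Product: 27 the target, [3-({3-[(4-hydroxy-2-methoxy-6-methylphenyl)carbonyl]-2,4-dihydroxy-6-methoxyphenyl}methyl)-2,6-dihydroxy-4-methoxyphenyl](2,4-dihydroxy-6-methylphenyl)methanone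
Conditions: H2 (1 atm), 10% Pd/C, EtOAc/MeOH, rt
Reagents that add atoms: none
Why: Catalytic hydrogenolysis cleaves the three benzyl ethers, while the hydrogen-bonded, fully ortho-substituted diaryl ketones and the diarylmethane bridge should survive at 1 atm and room temperature.

**Compound list**

1 | 5-methoxyresorcinol | COc1cc(O)cc(O)c1 | starting material
2 | 1-methoxy-3,5-bis(methoxymethoxy)benzene | COCOc1cc(OC)cc(OCOC)c1 | intermediate
3 | [4-methoxy-2,6-bis(methoxymethoxy)phenyl]lithium | [Li]c1c(OCOC)cc(OC)cc1OCOC | intermediate
4 | 2-bromo-5-methoxy-1,3-bis(methoxymethoxy)benzene | COCOc1cc(OC)cc(OCOC)c1Br | intermediate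
5 | 2-bromo-5-methoxy-3-(methoxymethoxy)phenol | COCOc1cc(OC)cc(O)c1Br | intermediate
6 | [2-bromo-5-methoxy-3-(methoxymethoxy)phenoxy]trimethylsilane | COCOc1cc(OC)cc(O[Si](C)(C)C)c1Br | intermediate
7 | [4-methoxy-2-(methoxymethoxy)-6-(trimethylsilyloxy)phenyl]lithium | [Li]c1c(OCOC)cc(OC)cc1O[Si](C)(C)C | intermediate
8 | lithium 5-methoxy-3-(methoxymethoxy)-2-(trimethylsilyl)phenolate | [Li+].[O-]c1cc(OC)cc(OCOC)c1[Si](C)(C)C | intermediate
9 | 5-methoxy-3-(methoxymethoxy)-2-(trimethylsilyl)phenyl trifluoromethanesulfonate | COCOc1cc(OC)cc(OS(=O)(=O)C(F)(F)F)c1[Si](C)(C)C | intermediate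
10 | methyl orsellinate (methyl 2,4-dihydroxy-6-methylbenzoate) | COC(=O)c1c(C)cc(O)cc1O | starting material
11 | methyl 2,4-bis(benzyloxy)-6-methylbenzoate | COC(=O)c1c(C)cc(OCc2ccccc2)cc1OCc1ccccc1 | intermediate
12 | 2,4-bis(benzyloxy)-6-methylbenzoic acid | Cc1cc(OCc2ccccc2)cc(OCc2ccccc2)c1C(=O)O | intermediate
13 | 5-methoxy-3-(methoxymethoxy)benzyne (1,2-didehydro-5-methoxy-3-(methoxymethoxy)benzene) | COCOC1=CC(OC)=CC#C1 | intermediate
14 | cesium 2-{[2,4-bis(benzyloxy)-6-methylbenzoyl]oxy}-4-methoxy-6-(methoxymethoxy)phenide | COCOc1cc(OC)cc(OC(=O)c2c(C)cc(OCc3ccccc3)cc2OCc2ccccc2)[c-]1.[Cs+] | intermediate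
15 | [2,4-bis(benzyloxy)-6-methylphenyl][2-hydroxy-4-methoxy-6-(methoxymethoxy)phenyl]methanone | COCOc1cc(OC)cc(O)c1C(=O)c1c(C)cc(OCc2ccccc2)cc1OCc1ccccc1 | intermediate
16 | [2,4-bis(benzyloxy)-6-methylphenyl](2,6-dihydroxy-4-methoxyphenyl)methanone | COc1cc(O)c(C(=O)c2c(C)cc(OCc3ccccc3)cc2OCc2ccccc2)c(O)c1 | intermediate
17 | [2,4-bis(benzyloxy)-6-methylphenyl]{3-[(dimethylamino)methyl]-2,6-dihydroxy-4-methoxyphenyl}methanone | CN(C)Cc1c(OC)cc(O)c(C(=O)c2c(C)cc(OCc3ccccc3)cc2OCc2ccccc2)c1O | intermediate
18 | methyl 4-(benzyloxy)-2-hydroxy-6-methylbenzoate | COC(=O)c1c(C)cc(OCc2ccccc2)cc1O | intermediate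
19 | methyl 4-(benzyloxy)-2-methoxy-6-methylbenzoate | COC(=O)c1c(C)cc(OCc2ccccc2)cc1OC | intermediate
20 | 4-(benzyloxy)-2-methoxy-6-methylbenzoic acid | COc1cc(OCc2ccccc2)cc(C)c1C(=O)O | intermediate
21 | 2-bromo-5-methoxy-3-(methoxymethoxy)phenyl 4-(benzyloxy)-2-methoxy-6-methylbenzoate | COCOc1cc(OC)cc(OC(=O)c2c(C)cc(OCc3ccccc3)cc2OC)c1Br | intermediate
22 | {2-[(4-benzyloxy-2-methoxy-6-methylbenzoyl)oxy]-4-methoxy-6-(methoxymethoxy)phenyl}lithium | [Li]c1c(OCOC)cc(OC)cc1OC(=O)c1c(C)cc(OCc2ccccc2)cc1OC | intermediate
23 | [4-(benzyloxy)-2-methoxy-6-methylphenyl][2-hydroxy-4-methoxy-6-(methoxymethoxy)phenyl]methanone | COCOc1cc(OC)cc(O)c1C(=O)c1c(C)cc(OCc2ccccc2)cc1OC | intermediate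
24 | [4-(benzyloxy)-2-methoxy-6-methylphenyl](2,6-dihydroxy-4-methoxyphenyl)methanone | COc1cc(O)c(C(=O)c2c(C)cc(OCc3ccccc3)cc2OC)c(O)c1 | intermediate
25 | 2-[2,4-bis(benzyloxy)-6-methylbenzoyl]-3-hydroxy-5-methoxy-6-methylidenecyclohexa-2,4-dien-1-one | C=C1C(OC)=CC(O)=C(C(=O)c2c(C)cc(OCc3ccccc3)cc2OCc2ccccc2)C1=O | intermediate
26 | {3-[(3-{[4-(benzyloxy)-2-methoxy-6-methylphenyl]carbonyl}-2,4-dihydroxy-6-methoxyphenyl)methyl]-2,6-dihydroxy-4-methoxyphenyl}[2,4-bis(benzyloxy)-6-methylphenyl]methanone | COc1cc(O)c(C(=O)c2c(C)cc(OCc3ccccc3)cc2OCc2ccccc2)c(O)c1Cc1c(OC)cc(O)c(C(=O)c2c(C)cc(OCc3ccccc3)cc2OC)c1O | intermediate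
27 | CNP0596095.0, [3-({3-[(4-hydroxy-2-methoxy-6-methylphenyl)carbonyl]-2,4-dihydroxy-6-methoxyphenyl}methyl)-2,6-dihydroxy-4-methoxyphenyl](2,4-dihydroxy-6-methylphenyl)methanone | COc1cc(O)c(C(=O)c2c(C)cc(O)cc2O)c(O)c1Cc1c(OC)cc(O)c(C(=O)c2c(C)cc(O)cc2OC)c1O | target

**Step count and risks**

Total step count: 18. Longest linear sequence: 10 steps (steps 1, 2, 3, 4, 5, 8, 9, 10, 17, 18, from 5-methoxyresorcinol).

Steps most likely to fail:

Step 8. The aryl anion may be protonated before the four-centre acyl shift onto the carbonyl, which is shielded by two ortho substituents, so the reaction would stop at the O-arylation stage. At 125 °C the product phenoxide may also be arylated by a second aryne. The fallback sets out from 5 and 12 and returns at 15. Acid 12 would be esterified with bromophenol 5 (DCC, DMAP, CH2Cl2, as in step 14) to 2-bromo-5-methoxy-3-(methoxymethoxy)phenyl 2,4-bis(benzyloxy)-6-methylbenzoate F1. n-BuLi in THF at −100 °C would effect bromine–lithium exchange to {2-[(2,4-bis(benzyloxy)-6-methylbenzoyl)oxy]-4-methoxy-6-(methoxymethoxy)phenyl}lithium F2. In this cold, proton-free medium F2 should undergo the anionic Fries acyl shift and give 15 after an acetic acid quench, with no fluoride, no heating and no aryne involved.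

Step 15. n-BuLi may add to the ester carbonyl or remove a benzylic proton of the ortho-methyl group in competition with the halogen–metal exchange, and the aryllithium may be quenched by such a proton before the acyl group has moved. The fallback sets out from 2 and 19 and returns at 24. Ester 19 would be reduced with LiAlH4 in THF to [4-(benzyloxy)-2-methoxy-6-methylphenyl]methanol F3, and MnO2 in CH2Cl2 would oxidise this to 4-(benzyloxy)-2-methoxy-6-methylbenzaldehyde F4. Bis-acetal 2 would be lithiated as in step 2 to aryllithium 3 and added to F4 at −78 °C, giving the racemic diaryl carbinol [4-(benzyloxy)-2-methoxy-6-methylphenyl][4-methoxy-2,6-bis(methoxymethoxy)phenyl]methanol F5. Dess–Martin oxidation would give [4-(benzyloxy)-2-methoxy-6-methylphenyl][4-methoxy-2,6-bis(methoxymethoxy)phenyl]methanone F6, and HCl in MeOH would remove both acetal ethers to reach 24. This path replaces the acyl shift by a 1,2-addition to an aldehyde, which has no ester to be attacked and tolerates crowding around the carbonyl far better.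

Step 17. The Mannich base may lose amine only at temperatures where the quinone methide is also captured by a second molecule of 17 or by the product (oligomerisation), and the methylene unit may scramble between the two phloroglucinol rings to give symmetric dimers. The fallback sets out from 17 and 24 and returns at 26. Amine 17 would be N-methylated with MeI in acetone at rt to the quaternary salt {3-[2,4-bis(benzyloxy)-6-methylbenzoyl]-2,4-dihydroxy-6-methoxyphenyl}methyl(trimethyl)ammonium iodide F7. After removal of excess MeI, F7 would be added slowly to excess 24 and K2CO3 in MeCN at 0 °C to rt, so that trimethylamine is expelled and quinone methide 25 is formed cold and at low stationary concentration, then trapped by 24 to give 26.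

Further compounds
F1 | step 8 | 2-bromo-5-methoxy-3-(methoxymethoxy)phenyl 2,4-bis(benzyloxy)-6-methylbenzoate | COCOc1cc(OC)cc(OC(=O)c2c(C)cc(OCc3ccccc3)cc2OCc2ccccc2)c1Br
F2 | step 8 | {2-[(2,4-bis(benzyloxy)-6-methylbenzoyl)oxy]-4-methoxy-6-(methoxymethoxy)phenyl}lithium | [Li]c1c(OCOC)cc(OC)cc1OC(=O)c1c(C)cc(OCc2ccccc2)cc1OCc1ccccc1
F3 | step 15 | [4-(benzyloxy)-2-methoxy-6-methylphenyl]methanol | COc1cc(OCc2ccccc2)cc(C)c1CO
F4 | step 15 | 4-(benzyloxy)-2-methoxy-6-methylbenzaldehyde | COc1cc(OCc2ccccc2)cc(C)c1C=O
F5 | step 15 | [4-(benzyloxy)-2-methoxy-6-methylphenyl][4-methoxy-2,6-bis(methoxymethoxy)phenyl]methanol (racemic) | COCOc1cc(OC)cc(OCOC)c1C(O)c1c(C)cc(OCc2ccccc2)cc1OC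
F6 | step 15 | [4-(benzyloxy)-2-methoxy-6-methylphenyl][4-methoxy-2,6-bis(methoxymethoxy)phenyl]methanone | COCOc1cc(OC)cc(OCOC)c1C(=O)c1c(C)cc(OCc2ccccc2)cc1OC
F7 | step 17 | {3-[2,4-bis(benzyloxy)-6-methylbenzoyl]-2,4-dihydroxy-6-methoxyphenyl}methyl(trimethyl)ammonium iodide | C[N+](C)(C)Cc1c(OC)cc(O)c(C(=O)c2c(C)cc(OCc3ccccc3)cc2OCc2ccccc2)c1O.[I-]
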